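**Retrosynthetic overview**
1. Target 12 ⇐ 11 by hydrogenolysis of two benzyl ethers; 11 ⇐ 10 by adding hydrogen to the exocyclic C4=C7' alkene from the face of the C3 hydroxyl, which sets C4.
2. 10 ⇐ 8 + 9 in one catalytic operation that makes the aryl–C7' bond and the C3–C4 bond; the C3–C4 bond closes the only ring built in the route, the γ-lactone O1–C2(=O)–C3–C4–C5, and C3 is set there by a chiral rhodium catalyst.
3. The plan rests on this feature: the tertiary carbinol C3 sits between the lactone carbonyl C2 and C4, so C2/C3 are the ester and ketone carbons of a 2-oxo ester whose ester oxygen O1 carries C5–C4≡C7' as a propargyl group, and the guaiacyl ring arrives at C7' as an arylboronic acid.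
4. 8 ⇐ arylpyruvic acid 6 + propargyl bromide 7; 6 ⇐ azlactone 4 ⇐ O-benzylsyringaldehyde 2 + N-acetylglycine 3; 2 ⇐ syringaldehyde 1.

Key step: step 5

Assumption: the sense of enantioinduction of (R)-BINAP on 8 cannot be predicted with certainty; the antipodal ligand is to be used if the first run should give the 3R lactone.
Remark: 6 and 8 are drawn as keto tautomers; both should exist largely as the conjugated enols and are to be handled under inert gas.

**Step 1**
Reactants: 1 syringaldehyde
Product: 2 4-(benzyloxy)-3,5-dimethoxybenzaldehyde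
Conditions: BnBr, K2CO3, DMF, 60 °C
Reagents that add atoms: benzyl bromide, BrCc1ccccc1
Why: Williamson ether synthesis on the phenoxide (acidified by the para formyl group) should give the benzyl ether, which tolerates the hot alkali of step 3 and is removed by hydrogenolysis at the end.

**Step 2**
Reactants: 2 4-(benzyloxy)-3,5-dimethoxybenzaldehyde; 3 N-acetylglycine
Product: 4 (Z)-4-[4-(benzyloxy)-3,5-dimethoxybenzylidene]-2-methyloxazol-5(4H)-one
Conditions: NaOAc, Ac2O, 110 °C
Reagents that add atoms: none
Why: Erlenmeyer–Plöchl azlactone synthesis, in which Ac2O cyclodehydrates 3 to 2-methyloxazol-5(4H)-one and its acidic C4 methylene condenses with the aldehyde (Perkin-type aldol and elimination) to the more stable Z benzylidene.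

**Step 3**
Reactants: 4 (Z)-4-[4-(benzyloxy)-3,5-dimethoxybenzylidene]-2-methyloxazol-5(4H)-one
Product: 6 3-[4-(benzyloxy)-3,5-dimethoxyphenyl]-2-oxopropanoic acid, via acetamidoacrylic acid 5 (not isolated)
Conditions: 10% aq. NaOH, reflux, N2; then aq. HCl, 0 °C
Reagents that add atoms: water, O
Why: Classical alkaline azlactone hydrolysis, in which hydroxide opens the ring to the acetamidoacrylate and then cleaves the enamide with loss of ammonia and acetate to the 2-oxo carboxylate, while the benzyl ether is inert to base and exclusion of air protects the enolate.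

**Step 4**
Reactants: 6 3-[4-(benzyloxy)-3,5-dimethoxyphenyl]-2-oxopropanoic acid; 7 propargyl bromide
Product: 8 prop-2-ynyl 3-[4-(benzyloxy)-3,5-dimethoxyphenyl]-2-oxopropanoate
Conditions: KHCO3, DMF, 0 °C to rt, N2
Reagents that add atoms: none
Why: SN2 O-alkylation of the carboxylate, where one equivalent of hydrogencarbonate deprotonates only the carboxylic acid and not the enol or C7–H, so enol alkylation and aldol self-condensation should be avoided and no carbodiimide activation of an enolizable keto acid is needed.

**Step 5**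
Reactants: 8 prop-2-ynyl 3-[4-(benzyloxy)-3,5-dimethoxyphenyl]-2-oxopropanoate; 9 [4-(benzyloxy)-3-methoxyphenyl]boronic acid
Product: 10 (S,Z)-4-[4-(benzyloxy)-3-methoxybenzylidene]-3-[4-(benzyloxy)-3,5-dimethoxybenzyl]-3-hydroxydihydrofuran-2(3H)-one
Conditions: [Rh(OH)((R)-binap)]2 (2.5 mol%), 9 (2 equiv), 1,4-dioxane/H2O (10:1), 40 °C, 8 added slowly by syringe pump, Ar
Reagents that add atoms: none
Why: Transmetalation of 9 to the hydroxorhodium complex (monovalent rhodium) gives an aryl–rhodium that adds syn across the terminal alkyne of 8, aryl to the unsubstituted carbon (new aryl–C7' bond) and rhodium to C4; the alkenyl–rhodium then inserts the neighbouring C3 ketone (new C3–C4 bond) and water releases the tertiary alcohol and returns Rh–OH. The closest known reaction type is the rhodium-catalysed arylative cyclization of alkynals and alkynones with arylboronic acids, applied here to a propargyl 2-oxo ester. The lactone ring O1–C2–C3–C4–C5 is closed by C–C bond formation in a 5-exo-trig mode, and the syn addition fixes the Z alkene (aryl cis to C3). The C3 stereocentre is set by the chiral bisphosphine on rhodium, which decides which face of the ketone meets the alkenyl–rhodium bond. The step needs aryl delivery to the terminal alkyne carbon, which the unsubstituted terminus secures (the regioisomeric alkenyl–rhodium could only close to a six-membered ring holding an E alkene), and it needs ketone insertion to run ahead of loss of the β-acyloxy group, protonolysis and a second alkyne insertion. The strongly electrophilic 1,2-dicarbonyl held beside rhodium, the aqueous medium that keeps the enol in exchange with the reactive keto form, the base-free catalyst and the slow addition of 8 are chosen to secure this.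

**Step 6**
Reactants: 10 (S,Z)-4-[4-(benzyloxy)-3-methoxybenzylidene]-3-[4-(benzyloxy)-3,5-dimethoxybenzyl]-3-hydroxydihydrofuran-2(3H)-one
Product: 11 (3S,4R)-4-[4-(benzyloxy)-3-methoxybenzyl]-3-[4-(benzyloxy)-3,5-dimethoxybenzyl]-3-hydroxydihydrofuran-2(3H)-one
Conditions: [Ir(cod)(PCy3)(py)]PF6 (5 mol%), H2 (1 atm), CH2Cl2, 0 °C to rt
Reagents that add atoms: none
Why: Hydroxyl-directed homogeneous hydrogenation (Crabtree catalyst), in which the C3–OH binds the cationic iridium and hydrogen is added to the exocyclic C4=C7' bond from the hydroxyl face (also the face away from the C3 benzyl group), so the new C4–H should end cis to the C3–OH (4R) while the benzyl ethers and the allylic C5–O bond stay intact.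

**Step 7**
Reactants: 11 (3S,4R)-4-[4-(benzyloxy)-3-methoxybenzyl]-3-[4-(benzyloxy)-3,5-dimethoxybenzyl]-3-hydroxydihydrofuran-2(3H)-one
Product: 12 (3S,4R)-3-hydroxy-4-(4-hydroxy-3-methoxybenzyl)-3-(4-hydroxy-3,5-dimethoxybenzyl)dihydrofuran-2(3H)-one
Conditions: H2 (1 atm), Pd/C, EtOAc/EtOH, rt
Reagents that add atoms: none
Why: Catalytic hydrogenolysis of the two aryl benzyl ethers, which should leave both stereocentres untouched because the C3–OH is homobenzylic and no allylic C–O bond remains once the alkene is saturated.

**Compound list**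
1 | syringaldehyde (4-hydroxy-3,5-dimethoxybenzaldehyde) | COc1cc(C=O)cc(OC)c1O | starting material
2 | 4-(benzyloxy)-3,5-dimethoxybenzaldehyde | COc1cc(C=O)cc(OC)c1OCc1ccccc1 | intermediate
3 | N-acetylglycine | CC(=O)NCC(=O)O | starting material
4 | (Z)-4-[4-(benzyloxy)-3,5-dimethoxybenzylidene]-2-methyloxazol-5(4H)-one | CC1=N/C(=C\c2cc(OC)c(OCc3ccccc3)c(OC)c2)C(=O)O1 | intermediate
5 | (Z)-2-acetamido-3-[4-(benzyloxy)-3,5-dimethoxyphenyl]prop-2-enoic acid (sodium salt in the flask, not isolated) | CC(=O)N/C(=C\c1cc(OC)c(OCc2ccccc2)c(OC)c1)C(=O)O | intermediate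
6 | 3-[4-(benzyloxy)-3,5-dimethoxyphenyl]-2-oxopropanoic acid | O=C(O)C(=O)Cc1cc(OC)c(OCc2ccccc2)c(OC)c1 | intermediate
7 | propargyl bromide (3-bromoprop-1-yne) | C#CCBr | starting material
8 | prop-2-ynyl 3-[4-(benzyloxy)-3,5-dimethoxyphenyl]-2-oxopropanoate | C#CCOC(=O)C(=O)Cc1cc(OC)c(OCc2ccccc2)c(OC)c1 | intermediate
9 | [4-(benzyloxy)-3-methoxyphenyl]boronic acid | OB(O)c1ccc(OCc2ccccc2)c(OC)c1 | starting material
10 | (S,Z)-4-[4-(benzyloxy)-3-methoxybenzylidene]-3-[4-(benzyloxy)-3,5-dimethoxybenzyl]-3-hydroxydihydrofuran-2(3H)-one | O=C1OC/C(=C/c2ccc(OCc3ccccc3)c(OC)c2)[C@@]1(O)Cc1cc(OC)c(OCc2ccccc2)c(OC)c1 | intermediate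
11 | (3S,4R)-4-[4-(benzyloxy)-3-methoxybenzyl]-3-[4-(benzyloxy)-3,5-dimethoxybenzyl]-3-hydroxydihydrofuran-2(3H)-one | COc1cc(C[C@@H]2COC(=O)[C@]2(O)Cc2cc(OC)c(OCc3ccccc3)c(OC)c2)ccc1OCc1ccccc1 | intermediate
12 | (3S,4R)-3-hydroxy-4-(4-hydroxy-3-methoxybenzyl)-3-(4-hydroxy-3,5-dimethoxybenzyl)dihydrofuran-2(3H)-one | COc1cc(C[C@@H]2COC(=O)[C@]2(O)Cc2cc(OC)c(O)c(OC)c2)ccc1O | target

Total step count: 7
Longest linear sequence: 7 steps (1 → 2 → 4 → 6 → 8 → 10 → 11 → 12)

**Steps most likely to fail**

1. Step 5 (key step). The alkenyl–rhodium may expel the β-acyloxy group (allene formation with release of the pyruvate), may be protonated while the ketone rests as its enol, or may insert further alkyne; enantiofacial discrimination at the ketone may also be insufficient. The fallback closes the same ring by reductive alkyne–ketone coupling, in which the metal sits on the distal alkyne carbon, no β-elimination is possible and the enol is only a reservoir. It sets out from 6. Propargyl alcohol is coupled with 1-(benzyloxy)-4-iodo-2-methoxybenzene (COc1cc(I)ccc1OCc1ccccc1; Sonogashira coupling, Pd(PPh3)2Cl2, CuI, Et3N, THF) to give 3-[4-(benzyloxy)-3-methoxyphenyl]prop-2-yn-1-ol F1. Appel bromination (CBr4, PPh3, CH2Cl2) should give 1-(benzyloxy)-4-(3-bromoprop-1-yn-1-yl)-2-methoxybenzene F2. Alkylation of 6 with F2 under the conditions of step 4 should give 3-[4-(benzyloxy)-3-methoxyphenyl]prop-2-yn-1-yl 3-[4-(benzyloxy)-3,5-dimethoxyphenyl]-2-oxopropanoate F3. Hydrogen-mediated asymmetric reductive cyclization ([Rh(cod)2]OTf, chiral biaryl bisphosphine, H2 1 atm, ClCH2CH2Cl, rt) through an oxarhodacyclopentene should then give (S,E)-4-[4-(benzyloxy)-3-methoxybenzylidene]-3-[4-(benzyloxy)-3,5-dimethoxybenzyl]-3-hydroxydihydrofuran-2(3H)-one F4, the geometric isomer of 10. Hydrogenation of F4 as in step 6 erases the alkene geometry and comes back to the route at 11.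

2. Step 6. Hydrogen may be delivered without hydroxyl coordination (lactone carbonyl or ether oxygens competing for iridium), the catalyst may be deactivated before the hindered trisubstituted alkene is consumed, or the double bond may migrate into the ring. The fallback replaces coordinative delivery by a sterically controlled radical hydrogenation through metal-hydride hydrogen-atom transfer. It sets out from 10 (Mn(dpm)3 cat., PhSiH3, t-BuOOH, i-PrOH, rt): the hydrogen atom should be transferred to C4 from the face opposite the C3 benzyl group, which is the hydroxyl face, and the benzylic C7' radical is then reduced. It comes back to the route at 11 and makes no new compound (F0).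

3. Step 3. The arylpyruvate may degrade in hot alkali by aldol self-condensation or oxidative cleavage of its enolate, or amide hydrolysis may stop at the acetamidoacrylate stage. The fallback avoids the azlactone by olefination to a masked enol, setting out from 2. Horner–Wadsworth–Emmons reaction with methyl 2-[(tert-butyldimethylsilyl)oxy]-2-(dimethoxyphosphoryl)acetate (LiN(SiMe3)2, THF, −78 °C to rt) should give methyl (Z)-3-[4-(benzyloxy)-3,5-dimethoxyphenyl]-2-[(tert-butyldimethylsilyl)oxy]prop-2-enoate F5; its double-bond geometry is of no consequence. Desilylation (Bu4NF, AcOH, THF, 0 °C) should give methyl 3-[4-(benzyloxy)-3,5-dimethoxyphenyl]-2-oxopropanoate F6. Cold saponification (LiOH, THF/H2O, 0 °C, N2; then aq. HCl) comes back to the route at 6.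

**Further compounds**
F1 | step 5 | 3-[4-(benzyloxy)-3-methoxyphenyl]prop-2-yn-1-ol | OCC#Cc1ccc(OCc2ccccc2)c(OC)c1
F2 | step 5 | 1-(benzyloxy)-4-(3-bromoprop-1-yn-1-yl)-2-methoxybenzene | BrCC#Cc1ccc(OCc2ccccc2)c(OC)c1
F3 | step 5 | 3-[4-(benzyloxy)-3-methoxyphenyl]prop-2-yn-1-yl 3-[4-(benzyloxy)-3,5-dimethoxyphenyl]-2-oxopropanoate | O=C(OCC#Cc1ccc(OCc2ccccc2)c(OC)c1)C(=O)Cc1cc(OC)c(OCc2ccccc2)c(OC)c1
F4 | step 5 | (S,E)-4-[4-(benzyloxy)-3-methoxybenzylidene]-3-[4-(benzyloxy)-3,5-dimethoxybenzyl]-3-hydroxydihydrofuran-2(3H)-one | O=C1OC/C(=C\c2ccc(OCc3ccccc3)c(OC)c2)[C@@]1(O)Cc1cc(OC)c(OCc2ccccc2)c(OC)c1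
F0 | step 6 | none | none
F5 | step 3 | methyl (Z)-3-[4-(benzyloxy)-3,5-dimethoxyphenyl]-2-[(tert-butyldimethylsilyl)oxy]prop-2-enoate | COC(=O)/C(O[Si](C)(C)C(C)(C)C)=C/c1cc(OC)c(OCc2ccccc2)c(OC)c1
F6 | step 3 | methyl 3-[4-(benzyloxy)-3,5-dimethoxyphenyl]-2-oxopropanoate | COC(=O)C(=O)Cc1cc(OC)c(OCc2ccccc2)c(OC)c1
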